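The target is a (2R,3R)-dihydroflavonol whose ring C oxygen O1 and carbonyl carbon C4 hang on neighbouring ring A carbons C8a and C4a. That ortho relationship is exploited by cutting ring C at O1–C2 and C3–C4: ring A becomes a salicylaldehyde dimethyl acetal (latent 4-methoxy ortho-quinone methide, carrying the C8 prenyl and two MOM ethers) and C2–C3 with ring B becomes a geometrically pure (E)-aryl enol pivalate. One chiral-acid-catalysed hetero-[4+2] addition then closes ring C, forms both bonds, sets the 2,3-trans pair and delivers C4 already oxygenated, so no C–H oxidation is needed beside the three allylic side chains. Ester cleavage, methoxy–hydroxy exchange, benzylic oxidation and MOM removal finish the synthesis.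

Key step: step 11

Remark: prenyl = 3-methylbut-2-en-1-yl, geranyl = (2E)-3,7-dimethylocta-2,6-dien-1-yl, MOM = methoxymethyl; compounds 22–26 carry flavan numbering (O1, C2, C3, C4, C4a, C5–C8, C8a).
Remark: C4 of 22–24 ends as the carbonyl carbon, so its configuration is immaterial; 22 and 23 are written as the all-trans isomers and 24 with C4 left open.
Remark: whichever catalyst enantiomer gives the 2R series is used in step 11; the first run shows the sense.

Step 1
Reactants: 1 2,4,6-trihydroxybenzaldehyde; 2 prenyl bromide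
Product: 3 2,4,6-trihydroxy-3-prenylbenzaldehyde
Conditions: KOH (1 equiv), H2O, 0 °C → rt
Reagents that add atoms: none
Why: Phenoxide C-alkylation of the ambident phloroglucinol anion, in which the two free ring carbons of 1 are equivalent so that mono-C-prenylation can give only 3, water favouring C- over O-alkylation.

Step 2
Reactants: 3 2,4,6-trihydroxy-3-prenylbenzaldehyde
Product: 4 2-hydroxy-4,6-bis(methoxymethoxy)-3-prenylbenzaldehyde
Conditions: MOMCl (2.1 equiv), i-Pr2NEt, CH2Cl2, 0 °C
Reagents that add atoms: chloromethyl methyl ether, COCCl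
Why: Williamson-type O-alkylation in which O4 (para to the formyl group, most acidic) and the unhindered O6 should react, while the hydroxyl at C2, wedged between formyl and prenyl and held in the stronger hydrogen bond, should stay free.

Step 3
Reactants: 4 2-hydroxy-4,6-bis(methoxymethoxy)-3-prenylbenzaldehyde
Product: 5 2-(dimethoxymethyl)-3,5-bis(methoxymethoxy)-6-prenylphenol
Conditions: HC(OMe)3, MeOH, PPTS (5 mol %), rt; Et3N, basic Al2O3 plug, used at once
Reagents that add atoms: trimethyl orthoformate, COC(OC)OC; methanol, CO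
Why: Acid-catalysed acetalisation driven by the orthoformate as water scavenger, under acid too mild to touch aryl MOM ethers or the prenyl group, with the labile acetal kept away from silica.

Step 4
Reactants: 6 resorcinol
Product: 7 1,3-bis(methoxymethoxy)benzene
Conditions: MOMCl, NaH, DMF, 0 °C → rt
Reagents that add atoms: chloromethyl methyl ether, COCCl
Why: Williamson ether synthesis on both phenoxides, a routine double protection that installs the two directing groups for the metalations that follow.

Step 5
Reactants: 7 1,3-bis(methoxymethoxy)benzene; 8 geranyl bromide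
Product: 10 2-geranyl-1,3-bis(methoxymethoxy)benzene, via 2-lithio-1,3-bis(methoxymethoxy)benzene 9 (not isolated)
Conditions: n-BuLi, THF, 0 °C; CuBr·SMe2 (10 mol %), then 8, −20 °C → rt
Reagents that add atoms: none
Why: Directed ortho-metalation at the carbon flanked by both MOM ethers followed by copper-catalysed SN2 allylation, which joins the primary carbon of the geranyl unit and keeps its (E) double bond.

Step 6
Reactants: 10 2-geranyl-1,3-bis(methoxymethoxy)benzene; 2 prenyl bromide
Product: 12 2-geranyl-1,3-bis(methoxymethoxy)-4-prenylbenzene, via 2-geranyl-4-lithio-1,3-bis(methoxymethoxy)benzene 11 (not isolated)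
Conditions: n-BuLi, TMEDA, THF, 0 °C; CuBr·SMe2 (10 mol %), then 2, −20 °C → rt
Reagents that add atoms: none
Why: Second directed ortho-metalation at one of the two equivalent ring positions next to a MOM ether, where complex-induced ring lithiation should outrun deprotonation of the allylic-benzylic CH2, followed by copper-catalysed SN2 allylation.

Step 7
Reactants: 12 2-geranyl-1,3-bis(methoxymethoxy)-4-prenylbenzene
Product: 14 3-geranyl-2,4-bis(methoxymethoxy)-5-prenylbenzaldehyde, via 2-geranyl-6-lithio-1,3-bis(methoxymethoxy)-4-prenylbenzene 13 (not isolated)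
Conditions: n-BuLi, TMEDA, THF, 0 °C; DMF, −78 → 0 °C; H2O
Reagents that add atoms: N,N-dimethylformamide, CN(C)C=O
Why: Third directed ortho-metalation at the only ring hydrogen left next to a MOM ether, trapped by DMF in a Bouveault-type formylation.

Step 8
Reactants: 14 3-geranyl-2,4-bis(methoxymethoxy)-5-prenylbenzaldehyde; 15 bis(pinacolboryl)methane
Product: 17 (E)-2-[3-geranyl-2,4-bis(methoxymethoxy)-5-prenylphenyl]vinylboronic acid pinacol ester, via lithiated bis(pinacolboryl)methane 16 (not isolated)
Conditions: 15, LiTMP (from 2,2,6,6-tetramethylpiperidine and n-BuLi), THF, 0 °C; then 14, −78 °C → rt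
Reagents that add atoms: none
Why: Boron–Wittig olefination, in which the α-boryl carbanion adds to the aldehyde and syn-elimination of a borate gives the trans-alkenyl boronate, fixing the alkene geometry that later becomes the 2,3-trans relationship.

Step 9
Reactants: 17 (E)-2-[3-geranyl-2,4-bis(methoxymethoxy)-5-prenylphenyl]vinylboronic acid pinacol ester
Product: 18 potassium (E)-{2-[3-geranyl-2,4-bis(methoxymethoxy)-5-prenylphenyl]vinyl}trifluoroborate
Conditions: KHF2, MeOH/H2O, rt
Reagents that add atoms: potassium hydrogen difluoride, F.[F-].[K+]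
Why: Ligand exchange at boron to the trifluoroborate needed for the copper coupling, under weakly acidic conditions that aryl MOM ethers tolerate and that leave the alkene geometry untouched.

Step 10
Reactants: 18 potassium (E)-{2-[3-geranyl-2,4-bis(methoxymethoxy)-5-prenylphenyl]vinyl}trifluoroborate; 19 pivalic acid
Product: 20 (E)-2-[3-geranyl-2,4-bis(methoxymethoxy)-5-prenylphenyl]vinyl pivalate
Conditions: CuBr (10 mol %), DMAP (20 mol %), 4 Å MS, O2 (1 atm), MeCN, 60 °C
Reagents that add atoms: none
Why: Chan–Lam-type oxidative copper-catalysed C–O coupling of an alkenyltrifluoroborate with a carboxylic acid, stereospecific with retention, so 20 is obtained as the pure (E) isomer, which O-acylation of an arylacetaldehyde enolate could not guarantee.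

Step 11
Reactants: 5 2-(dimethoxymethyl)-3,5-bis(methoxymethoxy)-6-prenylphenol; 20 (E)-2-[3-geranyl-2,4-bis(methoxymethoxy)-5-prenylphenyl]vinyl pivalate
Product: 22 (2R,3S,4R)-2-[3-geranyl-2,4-bis(methoxymethoxy)-5-prenylphenyl]-4-methoxy-5,7-bis(methoxymethoxy)-8-prenylchroman-3-yl pivalate, via methoxy-substituted ortho-quinone methide 21 (not isolated)
Conditions: TRIP-derived N-triflylphosphoramide (10 mol %) of the required handedness, 5 Å MS, toluene, −40 °C, slow addition of 5 (1.5 equiv); Et3N quench
Reagents that add atoms: none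
Why: Proposed new method: the acid protonates an acetal oxygen of 5, methanol leaves into the sieves, and the 2-hydroxyaryl oxocarbenium ion, in equilibrium with its conjugate base 21 (C8a=O, C4a=C4–OMe) held on the chiral anion, is attacked at C4 by enol carbon C3 of 20, after which O1 collapses onto the benzylic cation at C2 in an asynchronous inverse-demand hetero-[4+2] addition. The closest known reactions are acid-promoted [4+2] additions of salicylaldehyde acetals to styrenes, which give 4-alkoxyflavans, and chiral phosphoric acid or N-triflylphosphoramide catalysed cycloadditions of ortho-quinone methides with styrenes, whereas an enol ester as the 2π partner and absolute control with it are untested. Ring C, six-membered, closes by intermolecular (4+2) annulation, C3–C4 first and O1–C2 second, the second bond being the capture of a benzylic cation by the ring A oxygen. C2 is set by the face of the dienophile that the catalyst leaves open to the ion-paired heterodiene (2R intended), C3 follows from C2 because the addition across the (E) alkene is suprafacial (aryl and acyloxy trans, 3S by the priority rules, the same spatial sense as 3R in the target), and C4 follows the endo/exo preference and may be a mixture. The step needs regioselectivity (aryl on C2) and chemoselectivity over four trisubstituted side-chain alkenes: the 2,4-dioxygenated ring B stabilises positive charge at C2 far better than the weakly donating acyloxy group would at C3, and conjugation makes the enol ester the most electron-rich π bond present. A strong, confined acid is chosen because the dienophile has no hydrogen-bond donor, and the bulky pivalate resists transacylation by the methanol set free.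

Step 12
Reactants: 22 (2R,3S,4R)-2-[3-geranyl-2,4-bis(methoxymethoxy)-5-prenylphenyl]-4-methoxy-5,7-bis(methoxymethoxy)-8-prenylchroman-3-yl pivalate
Product: 23 (2R,3S,4R)-2-[3-geranyl-2,4-bis(methoxymethoxy)-5-prenylphenyl]-4-methoxy-5,7-bis(methoxymethoxy)-8-prenylchroman-3-ol
Conditions: i-Bu2AlH, CH2Cl2, −78 °C; aq KNa tartrate
Reagents that add atoms: none
Why: Reductive ester cleavage by hydride, fast even on a hindered pivalate at low temperature and inert towards MOM ethers, alkenes and the C4 ether, with the C3–O bond untouched so that C3 is retained.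

Step 13
Reactants: 23 (2R,3S,4R)-2-[3-geranyl-2,4-bis(methoxymethoxy)-5-prenylphenyl]-4-methoxy-5,7-bis(methoxymethoxy)-8-prenylchroman-3-ol
Product: 24 (2R,3S)-2-[3-geranyl-2,4-bis(methoxymethoxy)-5-prenylphenyl]-5,7-bis(methoxymethoxy)-8-prenylchromane-3,4-diol (both C4 epimers)
Conditions: PPTS (20 mol %), THF/H2O 4:1, rt
Reagents that add atoms: water, O
Why: SN1 solvolysis of the benzylic ether, since the three oxygens ortho and para to C4a let C4 ionise under acid far too weak for MOM cleavage, water captures the cation, and prior removal of the ester excludes acyloxonium formation and acyl shift, C2 and C3 taking no part.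

Step 14
Reactants: 24 (2R,3S)-2-[3-geranyl-2,4-bis(methoxymethoxy)-5-prenylphenyl]-5,7-bis(methoxymethoxy)-8-prenylchromane-3,4-diol
Product: 25 (2R,3R)-2-[3-geranyl-2,4-bis(methoxymethoxy)-5-prenylphenyl]-3-hydroxy-5,7-bis(methoxymethoxy)-8-prenylchroman-4-one
Conditions: activated MnO2 (excess), CH2Cl2, rt
Reagents that add atoms: none
Why: Chemoselective MnO2 oxidation of the benzylic C4 alcohol of either epimer beside the unactivated C3 alcohol and the side-chain alkenes, under neutral conditions that cannot enolise C3 or open ring C.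

Step 15
Reactants: 25 (2R,3R)-2-[3-geranyl-2,4-bis(methoxymethoxy)-5-prenylphenyl]-3-hydroxy-5,7-bis(methoxymethoxy)-8-prenylchroman-4-one
Product: 26 (2R,3R)-2-[3-geranyl-2,4-dihydroxy-5-prenylphenyl]-3,5,7-trihydroxy-8-prenylchroman-4-one
Conditions: 3 M aq HCl/MeOH 1:4, 45 °C, short reaction time
Reagents that add atoms: none
Why: Acid-catalysed acetal exchange (MOM removal) with methanol as formaldehyde acceptor, safe now that C4 is a ketone and no benzylic cation can form, the short time limiting cyclisation of the prenyl groups onto the freed phenols and the 2,3-trans arrangement being the stable one.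

Compound list
1 | 2,4,6-trihydroxybenzaldehyde | O=Cc1c(O)cc(O)cc1O | starting material
2 | prenyl bromide | CC(C)=CCBr | starting material
3 | 2,4,6-trihydroxy-3-prenylbenzaldehyde | O=Cc1c(O)cc(O)c(CC=C(C)C)c1O | intermediate
4 | 2-hydroxy-4,6-bis(methoxymethoxy)-3-prenylbenzaldehyde | O=Cc1c(OCOC)cc(OCOC)c(CC=C(C)C)c1O | intermediate
5 | 2-(dimethoxymethyl)-3,5-bis(methoxymethoxy)-6-prenylphenol | COC(OC)c1c(OCOC)cc(OCOC)c(CC=C(C)C)c1O | intermediate
6 | resorcinol | Oc1cccc(O)c1 | starting material
7 | 1,3-bis(methoxymethoxy)benzene | COCOc1cccc(OCOC)c1 | intermediate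
8 | geranyl bromide | CC(C)=CCC/C(C)=C/CBr | starting material
9 | 2-lithio-1,3-bis(methoxymethoxy)benzene | [Li]c1c(OCOC)cccc1OCOC | intermediate (not isolated)
10 | 2-geranyl-1,3-bis(methoxymethoxy)benzene | CC(C)=CCC/C(C)=C/Cc1c(OCOC)cccc1OCOC | intermediate
11 | 2-geranyl-4-lithio-1,3-bis(methoxymethoxy)benzene | CC(C)=CCC/C(C)=C/Cc1c(OCOC)c([Li])ccc1OCOC | intermediate (not isolated)
12 | 2-geranyl-1,3-bis(methoxymethoxy)-4-prenylbenzene | CC(C)=CCC/C(C)=C/Cc1c(OCOC)c(CC=C(C)C)ccc1OCOC | intermediate
13 | 2-geranyl-6-lithio-1,3-bis(methoxymethoxy)-4-prenylbenzene | CC(C)=CCC/C(C)=C/Cc1c(OCOC)c(CC=C(C)C)cc([Li])c1OCOC | intermediate (not isolated)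
14 | 3-geranyl-2,4-bis(methoxymethoxy)-5-prenylbenzaldehyde | CC(C)=CCC/C(C)=C/Cc1c(OCOC)c(CC=C(C)C)cc(C=O)c1OCOC | intermediate
15 | bis(pinacolboryl)methane | CC1(C)OB(CB2OC(C)(C)C(C)(C)O2)OC1(C)C | starting material
16 | lithiated bis(pinacolboryl)methane | [Li]C(B1OC(C)(C)C(C)(C)O1)B1OC(C)(C)C(C)(C)O1 | intermediate (not isolated)
17 | (E)-2-[3-geranyl-2,4-bis(methoxymethoxy)-5-prenylphenyl]vinylboronic acid pinacol ester | CC(C)=CCC/C(C)=C/Cc1c(OCOC)c(CC=C(C)C)cc(/C=C/B2OC(C)(C)C(C)(C)O2)c1OCOC | intermediate
18 | potassium (E)-{2-[3-geranyl-2,4-bis(methoxymethoxy)-5-prenylphenyl]vinyl}trifluoroborate | CC(C)=CCC/C(C)=C/Cc1c(OCOC)c(CC=C(C)C)cc(/C=C/[B-](F)(F)F)c1OCOC.[K+] | intermediate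
19 | pivalic acid | CC(C)(C)C(=O)O | starting material
20 | (E)-2-[3-geranyl-2,4-bis(methoxymethoxy)-5-prenylphenyl]vinyl pivalate | CC(C)=CCC/C(C)=C/Cc1c(OCOC)c(CC=C(C)C)cc(/C=C/OC(=O)C(C)(C)C)c1OCOC | intermediate
21 | 6-(methoxymethylidene)-3,5-bis(methoxymethoxy)-2-prenylcyclohexa-2,4-dien-1-one (exocyclic geometry open) | COC=C1C(OCOC)=CC(OCOC)=C(CC=C(C)C)C1=O | intermediate (not isolated)
22 | (2R,3S,4R)-2-[3-geranyl-2,4-bis(methoxymethoxy)-5-prenylphenyl]-4-methoxy-5,7-bis(methoxymethoxy)-8-prenylchroman-3-yl pivalate | CC(C)=CCC/C(C)=C/Cc1c(OCOC)c(CC=C(C)C)cc([C@H]2Oc3c(CC=C(C)C)c(OCOC)cc(OCOC)c3[C@@H](OC)[C@@H]2OC(=O)C(C)(C)C)c1OCOC | intermediate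
23 | (2R,3S,4R)-2-[3-geranyl-2,4-bis(methoxymethoxy)-5-prenylphenyl]-4-methoxy-5,7-bis(methoxymethoxy)-8-prenylchroman-3-ol | CC(C)=CCC/C(C)=C/Cc1c(OCOC)c(CC=C(C)C)cc([C@H]2Oc3c(CC=C(C)C)c(OCOC)cc(OCOC)c3[C@@H](OC)[C@@H]2O)c1OCOC | intermediate
24 | (2R,3S)-2-[3-geranyl-2,4-bis(methoxymethoxy)-5-prenylphenyl]-5,7-bis(methoxymethoxy)-8-prenylchromane-3,4-diol, C4 epimers | CC(C)=CCC/C(C)=C/Cc1c(OCOC)c(CC=C(C)C)cc([C@H]2Oc3c(CC=C(C)C)c(OCOC)cc(OCOC)c3C(O)[C@@H]2O)c1OCOC | intermediate
25 | (2R,3R)-2-[3-geranyl-2,4-bis(methoxymethoxy)-5-prenylphenyl]-3-hydroxy-5,7-bis(methoxymethoxy)-8-prenylchroman-4-one | CC(C)=CCC/C(C)=C/Cc1c(OCOC)c(CC=C(C)C)cc([C@H]2Oc3c(CC=C(C)C)c(OCOC)cc(OCOC)c3C(=O)[C@@H]2O)c1OCOC | intermediate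
26 | (2R,3R)-2-[3-geranyl-2,4-dihydroxy-5-prenylphenyl]-3,5,7-trihydroxy-8-prenylchroman-4-one | CC(C)=CCC/C(C)=C/Cc1c(O)c(CC=C(C)C)cc([C@H]2Oc3c(CC=C(C)C)c(O)cc(O)c3C(=O)[C@@H]2O)c1O | target

Total step count: 15. Longest linear sequence: 12 (steps 4–15, from resorcinol); the ring A branch is steps 1–3.

Steps most likely to fail

1. Step 11. The cation may be captured by the side-chain alkenes instead of the enol ester, the polarisation may be taken over by the enol oxygen so that the regiochemistry reverses, or facial selectivity may be poor because the dienophile offers the catalyst no hydrogen-bond handle. The fallback uses nucleophilic asymmetric epoxidation of a chalcone and epoxide opening, all known chemistry; it sets out from 4 and 14 and comes back at 25. Addition of MeMgBr (2.5 equiv, THF, 0 °C) to 4 gives the secondary benzylic alcohol F1, which MnO2 oxidises to the acetophenone F2. Claisen–Schmidt condensation of F2 with 14 (KOH, EtOH, rt) gives the 2'-hydroxychalcone F3, and silylation (TBSOTf, 2,6-lutidine) gives its TBS ether F4. Juliá–Colonna epoxidation (poly-L-leucine, urea–H2O2, DBU, THF) attacks only the enone and gives the (αR,βS)-epoxy ketone F5. Bu4NF/AcOH then frees the phenol, which under mild acid (PPTS, CH2Cl2) opens the epoxide at the benzylic carbon with inversion, giving 25 with C3 retained.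

2. Step 10. The electron-rich styryl trifluoroborate may protodeboronate, or the hindered carboxylate may couple too slowly. The fallback builds the enol ester from the homologated aldehyde; it sets out from 14 and comes back at 20. Wittig reaction with Ph3P=CHOMe (from (methoxymethyl)triphenylphosphonium chloride and KN(SiMe3)2) gives the methyl enol ether F6 as an E/Z mixture. Brief hydrolysis (1 M aq HCl, THF, 0 °C) gives the arylacetaldehyde F7. Enolisation and O-acylation (KN(SiMe3)2, THF, −78 °C; PivCl) give 20 together with its (Z) isomer, which is removed by chromatography.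

3. Step 2. The two MOM groups may distribute over O2 and O6, giving the wrong free phenol. The fallback fixes the position of the prenyl group by a sigmatropic shift; it sets out from 1 and comes back at 4. Bis-protection of symmetric 1 (MOMCl, i-Pr2NEt) can give only 2-hydroxy-4,6-bis(methoxymethoxy)benzaldehyde F8. O-alkylation with 3-chloro-3-methylbut-1-yne (DBU, CuCl2 cat., MeCN) gives the 1,1-dimethylpropargyl ether F9, and semi-hydrogenation (H2, Pd/CaCO3 poisoned with Pb(OAc)2, quinoline) gives the 1,1-dimethylallyl ether F10. Aromatic Claisen rearrangement (toluene, 110 °C) moves the allyl unit with allylic inversion to the only free ortho carbon, giving 4.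

Further compounds
F1 | step 11 | 1-[2-hydroxy-4,6-bis(methoxymethoxy)-3-prenylphenyl]ethan-1-ol (racemic) | CC(O)c1c(OCOC)cc(OCOC)c(CC=C(C)C)c1O
F2 | step 11 | 1-[2-hydroxy-4,6-bis(methoxymethoxy)-3-prenylphenyl]ethan-1-one | CC(=O)c1c(OCOC)cc(OCOC)c(CC=C(C)C)c1O
F3 | step 11 | (E)-3-[3-geranyl-2,4-bis(methoxymethoxy)-5-prenylphenyl]-1-[2-hydroxy-4,6-bis(methoxymethoxy)-3-prenylphenyl]prop-2-en-1-one | CC(C)=CCC/C(C)=C/Cc1c(OCOC)c(CC=C(C)C)cc(/C=C/C(=O)c2c(OCOC)cc(OCOC)c(CC=C(C)C)c2O)c1OCOC
F4 | step 11 | (E)-1-[2-(tert-butyldimethylsilyloxy)-4,6-bis(methoxymethoxy)-3-prenylphenyl]-3-[3-geranyl-2,4-bis(methoxymethoxy)-5-prenylphenyl]prop-2-en-1-one | CC(C)=CCC/C(C)=C/Cc1c(OCOC)c(CC=C(C)C)cc(/C=C/C(=O)c2c(OCOC)cc(OCOC)c(CC=C(C)C)c2O[Si](C)(C)C(C)(C)C)c1OCOC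
F5 | step 11 | [2-(tert-butyldimethylsilyloxy)-4,6-bis(methoxymethoxy)-3-prenylphenyl]{(2R,3S)-3-[3-geranyl-2,4-bis(methoxymethoxy)-5-prenylphenyl]oxiran-2-yl}methanone | CC(C)=CCC/C(C)=C/Cc1c(OCOC)c(CC=C(C)C)cc([C@@H]2O[C@H]2C(=O)c3c(OCOC)cc(OCOC)c(CC=C(C)C)c3O[Si](C)(C)C(C)(C)C)c1OCOC
F6 | step 10 | 1-geranyl-5-(2-methoxyvinyl)-2,6-bis(methoxymethoxy)-3-prenylbenzene (E/Z mixture) | CC(C)=CCC/C(C)=C/Cc1c(OCOC)c(CC=C(C)C)cc(C=COC)c1OCOC
F7 | step 10 | 2-[3-geranyl-2,4-bis(methoxymethoxy)-5-prenylphenyl]acetaldehyde | CC(C)=CCC/C(C)=C/Cc1c(OCOC)c(CC=C(C)C)cc(CC=O)c1OCOC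
F8 | step 2 | 2-hydroxy-4,6-bis(methoxymethoxy)benzaldehyde | O=Cc1c(O)cc(OCOC)cc1OCOC
F9 | step 2 | 2,4-bis(methoxymethoxy)-6-(2-methylbut-3-yn-2-yloxy)benzaldehyde | C#CC(C)(C)Oc1cc(OCOC)cc(OCOC)c1C=O
F10 | step 2 | 2,4-bis(methoxymethoxy)-6-(2-methylbut-3-en-2-yloxy)benzaldehyde | C=CC(C)(C)Oc1cc(OCOC)cc(OCOC)c1C=O
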